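If I change the precatalyst charge in the larch flask, by what factor does the rate at 10% conversion move? No run varies that charge, so I need a quantity from the readings that can be carried to another charge.

| flask | starting material | precatalyst | remark |
|---|---|---|---|
| larch | 10 mM | 17 µM | the very flask that is asked about, followed so far |
| maple | 6.7 mM | 17 µM | run made earlier |
| flask | 10 mM | 17 µM |  |

- larch (time / s: product / %, starting material / %): 10.0: 1, 97; 15.0: 2, 96; 25.0: 4, 94; 30.0: 7, 92; 40.0: 13, 92
- maple (time / s: product / %, starting material / %): 10.0: 3, 101; 12.0: 3, 98; 20.0: 2, 95; 40.0: 13, 87; 60.0: 22, 73; 90.0: 43, 55

(each reading ± 1.5 percentage points)

- factor on the rate of making product when 10% of the starting material are converted if precatalyst is charged twice over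
- factor on the rate when 10% of the starting material are converted if precatalyst is charged at 3.0 µM instead

- no earlier run changes the charge of precatalyst; that part of a forecast is a guess

Both runs start with a lag (an induction period), and both stand at 13% product at 40.0 s, so I treat them as sharing one clock. Suppose conversion grows as the charge times time to a power. Dividing the rate by the conversion per elapsed time then removes time and leaves that power. In larch, product passes 10% near 35.0 s and is climbing there at 0.00600 /s of the charge, which gives 2.10. I call this the lag exponent: rate times time, divided by conversion. At fixed conversion, the rate then goes as the charge to one over this exponent.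

The second way uses maple, from 20.0 s to 60.0 s. Product gives 2.18, but starting material lost gives 1.54. The product figure is the one I distrust, since it rests on a reading of 2%: one scatter higher, it becomes 1.67. I keep the larch value, read at the conversion asked about, and reckon 1.39 for doubling and 0.438 for 3.0 µM.

The forecast, reckoned its own way, says 1.4 (1.1 to 2) and 0.42 (0.18 to 0.7), since more precatalyst arrives sooner, “when less activation has occurred”.

The flask gives 1.39 and 0.373, both within the forecast's tolerance.

    2 catalyst intermediate ⇌ resting dimer, settled at all times (K = 2.80 × 10⁵ /M)
    starting material + free catalyst ⇌ catalyst intermediate (K = 3100 /M, k = 2000 /M/s)
    catalyst intermediate → free catalyst + product (k = 23.0 /s)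
    precatalyst ⇌ free catalyst (K = 1.80, k = 0.0120 /s)

Doubling the precatalyst multiplies the time to 10% by 0.721 and the rate by 1.39; their product is 1.00, so rate times time at that conversion, and with it the lag exponent, stays the same across that change, though this says nothing of the exponent's value. The factor for doubling corresponds to a power of 2.10 in the rule on the charge. At 3.0 µM the factor falls below my 0.438, which corresponds to a power of 1.76 in that rule. In the flask, precatalyst falls from 75.8% at 0.400 min to 33.2% at 2.00 min while product rises from 4.35% to 52.4%. Precatalyst then stays near that share while turnover continues, and at 4.00 min starting material stands at 5.95%, with free catalyst at 64.2% of the catalyst charged.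

The readings are simulated with made-up constants; noise was put on by code.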